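**Retrosynthetic overview**
1. 28 ⇐ 26: a single reductive operation (N–O hydrogenolysis with imine hydrolysis, butenolide hydrogenation, lactonisation) unmasks C9=O and C11–OH, sets C20 and closes ring C.
2. 26 ⇐ 22 + silyloxyfuran 24: vinylogous Mannich reaction at C3 of the macrobicyclic N-acyliminium ion. Ring D arrives preformed, and C3 and C18 are set.
3. Key step, 22 ⇐ 21: intramolecular nitrile oxide/Z-olefin cycloaddition makes C9–C10 and O–C11. Ring A (eleven-membered) and the isoxazoline form in one operation, and C10 and C11 are set.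
4. 20 ⇐ 11 + 5-aminopentanol: lactone-to-lactam ring switch (ring B), then Z-Wittig olefination, oxidation and oxime formation.
5. 11 ⇐ ozonolysis and Davis hydroxylation of Diels–Alder adduct 7, made from menthyloxyfuranone 4 and silyloxydiene 6 (sets C1, C12, C13). Ring order: temporary cyclohexene → B → A + isoxazoline → D attached → C.

**Atom labels (tuberostemonine numbering)**
- C1 = C(OH); C2; C3; N4; C5–C8 = (CH2)4.
- C9 = ketone; C9a = lactam C=O; C10 = CHEt; C11 = CH–O; C12; C13 = CHMe; C14 = C=O of fused lactone.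
- C18–C21 = pendant lactone.
- Ring A = 11-membered ring, B = pyrrolidinone, C = fused lactone, D = pendant lactone.

**Assumption:** acetal-type centres that are destroyed later (C3–OMe, the C11 lactol carbon, the oxime C=N) are carried as mixtures and drawn without configuration.

Step 1
Reactants: 1 furfural
Product: 2 5-hydroxyfuran-2(5H)-one
Conditions: O2, visible light, rose bengal (cat.), MeOH, rt
Reagents that add atoms: oxygen, O=O
Why: Singlet-oxygen [4+2] photooxygenation of the furan gives an endoperoxide that MeOH solvolyses with loss of the formyl carbon (Schenck-type furfural oxidation); the hemiacetal carbon is racemic and is fixed in step 2.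

Step 2
Reactants: 2 5-hydroxyfuran-2(5H)-one; 3 (−)-menthol
Product: 4 (5R)-5-[(1R,2S,5R)-menthyloxy]furan-2(5H)-one
Conditions: camphorsulfonic acid (cat.), neat, 100 °C; crystallise from petroleum ether
Reagents that add atoms: none
Why: In this acid-catalysed pseudo-acid acetalisation the two C5 epimers interconvert under the acid and the 5R epimer crystallises, so cheap menthol fixes the absolute configuration of the whole route.

Step 3
Reactants: 5 ethyl vinyl ketone
Product: 6 (Z)-3-(tert-butyldimethylsilyloxy)penta-1,3-diene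
Conditions: TBSOTf, Et3N, Et2O, 0 °C to rt
Reagents that add atoms: tert-butyldimethylsilyl triflate, CC(C)(C)[Si](C)(C)OS(=O)(=O)C(F)(F)F
Why: Soft enolisation (silyl triflate/amine) at the only enolisable side gives the Z silyl enol ether, which places the methyl group "outside" on the s-cis diene.

Step 4
Reactants: 4 menthyloxyfuranone; 6 silyloxydiene
Product: 7 (3R,3aR,4S,7aS)-5-(tert-butyldimethylsilyloxy)-3-(menthyloxy)-4-methyl-3a,4,7,7a-tetrahydroisobenzofuran-1(3H)-one
Conditions: toluene, BHT (cat.), 110 °C, sealed tube, 72 h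
Reagents that add atoms: none
Why: In this thermal normal-demand Diels–Alder reaction the enol-ether carbon carrying the methyl group bonds to the butenolide β-carbon (para rule, Mukaiyama–Michael polarity), and the diene adds anti to the menthyloxy group and endo, so C12, C13 (methyl cis to the lactone) and the cis ring-fusion carbon C1 are set in one step.

Step 5
Reactants: 7 Diels–Alder adduct
Product: 9 (3R,3aR,4S,7aR)-7a-hydroxy derivative of 7, via potassium enolate 8 (not isolated)
Conditions: KN(SiMe3)2, THF, −78 °C; 2-(phenylsulfonyl)-3-phenyloxaziridine, −78 °C; AcOH quench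
Reagents that add atoms: 2-(phenylsulfonyl)-3-phenyloxaziridine, O=S(=O)(c1ccccc1)N1OC1c1ccccc1
Why: In this Davis enolate oxidation the ring-fusion C1–H is the only acidic site and the oxidant attacks trans to the vicinal C12–C13 bond (the face used in tandem additions to 4, and the one that keeps the cis fusion), so OH replaces H with retention to give (1R), while the silyl enol ether is inert at −78 °C.

Step 6
Reactants: 9 hydroxy lactone
Product: 11 (2S)-2-[(2R,3R,4R)-4-hydroxy-2-(menthyloxy)-5-oxo-4-(2-oxoethyl)tetrahydrofuran-3-yl]propanoic acid, via silyl ester 10 (not isolated)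
Conditions: O3, CH2Cl2/MeOH, −78 °C; Me2S, −78 °C to rt; aqueous work-up at pH 5
Reagents that add atoms: ozone, [O-][O+]=O
Why: Ozonolysis of the silyl enol ether opens the temporary cyclohexene to an aldehyde (C3) and a silyl ester (C14) that hydrolyses on work-up, so the two termini emerge already differentiated in oxidation level and no stereocentre is touched.

Step 7
Reactants: 11 aldehyde acid; 12 5-aminopentan-1-ol
Product: 15 (3R)-3-hydroxy-1-(5-hydroxypentyl)-5-methoxy-3-[(3R,4S)-2-hydroxy-4-methyl-5-oxotetrahydrofuran-3-yl]pyrrolidin-2-one, via ring-opened aldehyde acid 13 (not isolated), via hydroxylactam lactol 14 (not isolated)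
Conditions: MeOH, rt, 12 h (1.0 equiv 12); then PPTS (10 mol %), rt, 1 h
Reagents that add atoms: methanol, CO
Why: In this lactone-to-lactam ring switch the amine condenses with the free C3 aldehyde, the carbinolamine nitrogen acylates itself on the acylal-type lactone carbonyl C9a through a five-membered transition state, the expelled hemiacetal loses menthol, the C14 acid catches the freed C11 aldehyde as a lactol, and only the more easily ionised N-acyl hemiaminal exchanges OH for OMe; C1, C12 and C13 survive because no basic amine remains when the epimerisable aldehyde appears.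

Step 8
Reactants: 15 methoxylactam lactol; 16 propyltriphenylphosphonium bromide
Product: 18 methyl (2S,3R,4Z)-3-[(3R)-3-hydroxy-1-(5-hydroxypentyl)-5-methoxy-2-oxopyrrolidin-3-yl]-2-methylhept-4-enoate, via Z-alkenyl acid 17 (not isolated)
Conditions: 16, NaN(SiMe3)2 (5 equiv each), THF, 0 °C; add 15, −78 to 0 °C; citric acid work-up; then TMSCHN2, toluene/MeOH, 0 °C
Reagents that add atoms: (trimethylsilyl)diazomethane, C[Si](C)(C)C=[N+]=[N-]
Why: In this salt-free Wittig olefination of a lactol (prostaglandin-type) base opens the lactol to the aldehyde carboxylate, the non-stabilised ylide gives the Z-alkene kinetically and faster than retro-aldol or C12 epimerisation, the N,O-acetal is base-stable, and the esterification masks the acid, which would otherwise add to the nitrile oxide.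

Step 9
Reactants: 18 hydroxy ester
Product: 20 oxime of the C9 aldehyde (E/Z mixture), via aldehyde 19 (not isolated)
Conditions: TEMPO (10 mol %), PhI(OAc)2, CH2Cl2, rt; then NH2OH·HCl, pyridine, EtOH, rt
Reagents that add atoms: hydroxylamine hydrochloride, NO.Cl
Why: The TEMPO/PhI(OAc)2 oxidation stops at the aldehyde and leaves the tertiary alcohol and the Z-alkene alone, and the oxime condensation follows in the same flask.

Step 10 (key step)
Reactants: 20 oxime
Product: 22 isoxazoline-bridged macrobicycle (ring A closed; C9=N–O–C11; 3-OMe lactam; methyl ester on C13), via nitrile oxide 21 (not isolated)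
Conditions: aq NaOCl, CH2Cl2, 0 °C to rt, syringe-pump addition of 20 (final 1 mM)
Reagents that add atoms: none
Why: This intramolecular nitrile oxide–olefin [3+2] cycloaddition (INOC) closes the eleven-membered carbocycle and the isoxazoline at once: the dipole carbon bonds to the less hindered distal alkene carbon C10 (the larger, less strained ring), suprafacial addition to the Z-alkene gives the syn C10/C11 pair, and allylic 1,3-strain puts H12 inside, the tether-bearing C1 outside and C13 anti, so only the alkene face that leads to the target configuration at C10 and C11 (C1 and C10 cis about C11–C12) is reachable.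

Step 11
Reactants: 23 3-methylfuran-2(5H)-one
Product: 24 tert-butyldimethyl[(3-methylfuran-2-yl)oxy]silane
Conditions: TBSOTf, Et3N, CH2Cl2, 0 °C
Reagents that add atoms: tert-butyldimethylsilyl triflate, CC(C)(C)[Si](C)(C)OS(=O)(=O)C(F)(F)F
Why: Soft enolisation of the butenolide gives the aromatic 2-silyloxyfuran, a γ-selective dienolate equivalent.

Step 12
Reactants: 22 macrobicyclic N,O-acetal; 24 silyloxyfuran
Product: 26 (3S,18S)-butenolide adduct of 22, via N-acyliminium triflate 25 (not isolated)
Conditions: TMSOTf (20 mol %), CH2Cl2, −78 °C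
Reagents that add atoms: none
Why: In this vinylogous Mannich reaction of a cyclic N-acyliminium ion the face of ring B carrying C12 and the eight-atom bridge is blocked, so the furan γ-carbon adds syn to the small C1–OH to give (3S), and the usual compact transition state of 2-silyloxyfurans with five-membered N-acyliminium ions gives the threo (18S) relationship used in Stemona lactone syntheses.

Step 13
Reactants: 26 butenolide isoxazoline
Product: 28 CNP0221273.1 (target), via hydroxy ketone ester 27 (not isolated)
Conditions: H2 (1 atm), Raney Ni, B(OH)3, MeOH/H2O 5:1, rt; filter; then PPTS (10 mol %), toluene, 40 °C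
Reagents that add atoms: water, O
Why: Buffered Raney Ni hydrogenolysis of the isoxazoline N–O bond with imine hydrolysis gives the β-hydroxy ketone without C10 epimerisation, the same catalyst hydrogenates the butenolide from the face opposite the C3 substituent (cis C18/C20, 20S), and the secondary C11–OH rather than the hindered tertiary C1–OH lactonises onto the γ-ester under mild acid, which avoids β-elimination.

**Compound list**
1 | furfural | O=Cc1ccco1 | starting material
2 | 5-hydroxyfuran-2(5H)-one | O=C1C=CC(O)O1 | intermediate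
3 | (−)-menthol, (1R,2S,5R) | O[C@@H]1C[C@H](C)CC[C@H]1C(C)C | starting material
4 | (5R)-5-(l-menthyloxy)furan-2(5H)-one | O=C1C=C[C@H](O[C@@H]2C[C@H](C)CC[C@H]2C(C)C)O1 | intermediate
5 | ethyl vinyl ketone | C=CC(=O)CC | starting material
6 | (Z)-3-(TBSO)penta-1,3-diene | C=C/C(O[Si](C)(C)C(C)(C)C)=C/C | intermediate
7 | endo, anti Diels–Alder adduct (3R,3aR,4S,7aS) | O=C1O[C@@H](O[C@@H]3C[C@H](C)CC[C@H]3C(C)C)[C@@H]2[C@H](C)C(O[Si](C)(C)C(C)(C)C)=CC[C@H]12 | intermediate
8 | potassium enolate of 7 | [K+].[O-]C1=C2CC=C(O[Si](C)(C)C(C)(C)C)[C@@H](C)[C@H]2[C@H](O[C@@H]3C[C@H](C)CC[C@H]3C(C)C)O1 | intermediate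
9 | 7a-hydroxy lactone (3R,3aR,4S,7aR) | O=C1O[C@@H](O[C@@H]3C[C@H](C)CC[C@H]3C(C)C)[C@@H]2[C@H](C)C(O[Si](C)(C)C(C)(C)C)=CC[C@]12O | intermediate
10 | aldehyde TBS ester | O=C1O[C@@H](O[C@@H]2C[C@H](C)CC[C@H]2C(C)C)[C@H]([C@H](C)C(=O)O[Si](C)(C)C(C)(C)C)[C@]1(O)CC=O | intermediate
11 | aldehyde acid | O=C1O[C@@H](O[C@@H]2C[C@H](C)CC[C@H]2C(C)C)[C@H]([C@H](C)C(O)=O)[C@]1(O)CC=O | intermediate
12 | 5-aminopentan-1-ol | NCCCCCO | starting material
13 | ring-opened hydroxylactam aldehyde acid | OCCCCCN1C(=O)[C@@](O)(CC1O)[C@H](C=O)[C@H](C)C(O)=O | intermediate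
14 | hydroxylactam lactol | OCCCCCN1C(=O)[C@@](O)(CC1O)[C@@H]2C(O)OC(=O)[C@H]2C | intermediate
15 | methoxylactam lactol | OCCCCCN1C(=O)[C@@](O)(CC1OC)[C@@H]2C(O)OC(=O)[C@H]2C | intermediate
16 | propyltriphenylphosphonium bromide | CCC[P+](c1ccccc1)(c1ccccc1)c1ccccc1.[Br-] | starting material
17 | Z-alkenyl acid | OCCCCCN1C(=O)[C@@](O)(CC1OC)[C@H](/C=C\CC)[C@H](C)C(O)=O | intermediate
18 | Z-alkenyl methyl ester, primary alcohol | OCCCCCN1C(=O)[C@@](O)(CC1OC)[C@H](/C=C\CC)[C@H](C)C(=O)OC | intermediate
19 | C9 aldehyde | O=CCCCCN1C(=O)[C@@](O)(CC1OC)[C@H](/C=C\CC)[C@H](C)C(=O)OC | intermediate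
20 | C9 oxime | ON=CCCCCN1C(=O)[C@@](O)(CC1OC)[C@H](/C=C\CC)[C@H](C)C(=O)OC | intermediate
21 | nitrile oxide | [O-][N+]#CCCCCN1C(=O)[C@@](O)(CC1OC)[C@H](/C=C\CC)[C@H](C)C(=O)OC | intermediate
22 | isoxazoline macrobicycle | CC[C@@H]1C(=NO3)CCCCN2C(=O)[C@@](O)(CC2OC)[C@@H]([C@H](C)C(=O)OC)[C@H]13 | intermediate
23 | 3-methylfuran-2(5H)-one | CC1=CCOC1=O | starting material
24 | 3-methyl-2-(TBSO)furan | Cc1ccoc1O[Si](C)(C)C(C)(C)C | intermediate
25 | N-acyliminium triflate | CC[C@@H]1C(=NO3)CCCC[N+]2C(=O)[C@@](O)(CC=2)[C@@H]([C@H](C)C(=O)OC)[C@H]13.[O-]S(=O)(=O)C(F)(F)F | intermediate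
26 | butenolide isoxazoline | CC[C@@H]1C(=NO3)CCCCN2C(=O)[C@@](O)(C[C@H]2[C@@H]2C=C(C)C(=O)O2)[C@@H]([C@H](C)C(=O)OC)[C@H]13 | intermediate
27 | C11-hydroxy C9-ketone methyl ester | CC[C@@H]1C(=O)CCCCN2C(=O)[C@@](O)(C[C@H]2[C@@H]2C[C@H](C)C(=O)O2)[C@@H]([C@H](C)C(=O)OC)[C@H]1O | intermediate
28 | CNP0221273.1 | CC[C@@H]1C(=O)CCCCN2C(=O)[C@@](O)(C[C@H]2[C@@H]2C[C@H](C)C(=O)O2)[C@@H]2[C@H]1OC(=O)[C@H]2C | target

**Step count**
- Total steps: 13.
- Longest linear sequence: 11 (steps 1, 2, 4, 5, 6, 7, 8, 9, 10, 12, 13).
- No protecting-group steps are used.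

**Three steps most likely to fail, each with a fallback**

Step 4 (slow thermal cycloaddition, endo/exo or regiochemical leakage). The fallback sets out from 4 and 5 and replaces the concerted cycloaddition with an anionic Michael–Michael annulation. Compound 5 is deprotonated on its ethyl side with LiN(iPr)2 (THF, −78 °C), and the cross-conjugated lithium dienolate is added to 4. The first Michael bond (C12–C13) forms anti to the menthyloxy group. The resulting lactone enolate then closes onto the vinyl ketone to give the cis-fused keto lactone F1. Kinetic enolisation on the CH2 side (LiN(iPr)2, TBSCl, THF/DMPU, −78 °C) returns to the route at 7.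

Step 10 (furoxan dimerisation or no ring closure of the sluggish Z-alkene). The fallback sets out from 18 and changes the dipole to a silyl nitronate, which does not dimerise and can be heated for long periods. I2/PPh3/imidazole gives the primary iodide F2, and AgNO2 in Et2O gives the nitroalkane F3. TMSCl/Et3N in benzene at 60 °C under high dilution forms the trimethylsilyl nitronate F4. F4 undergoes the intramolecular silyl nitronate–olefin cycloaddition to give the N-(trimethylsilyloxy)isoxazolidine macrobicycle F5. Brief exposure to dilute HCl in Et2O eliminates silanol and returns to the route at 22.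

Step 12 (poor C3/C18 selectivity or low reactivity of the bridged N-acyliminium ion). The fallback sets out from 22 and builds ring D through the C18–C19 bond instead of the C3–C18 bond. Potassium vinyltrifluoroborate with BF3·OEt2 gives the 3-vinyl lactam F6, attacking the same open face. Ozonolysis (O3, then Me2S) gives the 3-formyl lactam F7. Zn with methyl 2-(bromomethyl)acrylate (THF/aq NH4Cl, Barbier allylation) gives the hydroxy ester F8, which lactonises to the α-methylene-γ-butyrolactone F9. The conditions of step 13 hydrogenate the exocyclic methylene, again from the face opposite C3, and cleave the isoxazoline, so the route is rejoined at 27.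

**Further compounds**
F1 | step 4 | cis-fused keto lactone (desilyl 7) | O=C1O[C@@H](O[C@@H]3C[C@H](C)CC[C@H]3C(C)C)[C@@H]2[C@H](C)C(=O)CC[C@H]12
F2 | step 10 | primary iodide | ICCCCCN1C(=O)[C@@](O)(CC1OC)[C@H](/C=C\CC)[C@H](C)C(=O)OC
F3 | step 10 | nitroalkane | [O-][N+](=O)CCCCCN1C(=O)[C@@](O)(CC1OC)[C@H](/C=C\CC)[C@H](C)C(=O)OC
F4 | step 10 | trimethylsilyl nitronate | C[Si](C)(C)O[N+]([O-])=CCCCCN1C(=O)[C@@](O)(CC1OC)[C@H](/C=C\CC)[C@H](C)C(=O)OC
F5 | step 10 | N-(trimethylsilyloxy)isoxazolidine macrobicycle | CC[C@@H]1C(N(O[Si](C)(C)C)O3)CCCCN2C(=O)[C@@](O)(CC2OC)[C@@H]([C@H](C)C(=O)OC)[C@H]13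
F6 | step 12 | 3-vinyl lactam | CC[C@@H]1C(=NO3)CCCCN2C(=O)[C@@](O)(C[C@H]2C=C)[C@@H]([C@H](C)C(=O)OC)[C@H]13
F7 | step 12 | 3-formyl lactam | CC[C@@H]1C(=NO3)CCCCN2C(=O)[C@@](O)(C[C@H]2C=O)[C@@H]([C@H](C)C(=O)OC)[C@H]13
F8 | step 12 | C18 hydroxy ester | CC[C@@H]1C(=NO3)CCCCN2C(=O)[C@@](O)(C[C@H]2[C@@H](O)CC(=C)C(=O)OC)[C@@H]([C@H](C)C(=O)OC)[C@H]13
F9 | step 12 | α-methylene-γ-butyrolactone | CC[C@@H]1C(=NO3)CCCCN2C(=O)[C@@](O)(C[C@H]2[C@@H]2CC(=C)C(=O)O2)[C@@H]([C@H](C)C(=O)OC)[C@H]13
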